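(All runs were computed for substances that don't exist.)

An error in the ratio [isomer of the product A]/[target] at 20.0 h reaches the answer at 4.0 d multiplied by 7.33, if you run that ratio on in a straight line from the last two readings of the summer run.

- summer: starting material 1.4 M; the very flask that is asked about, followed so far
- flask: starting material 1.4 M; time 4.0 d

summer run (percent of the starting material charged)

| time / h | target / % | isomer of the product A / % |
|---|---|---|
| 1.50 | 10.5 | 0.2 |
| 4.00 | 20.9 | 1.1 |
| 8.00 | 26.9 | 1.7 |
| 20.0 | 25.0 | 2.6 |

(scatter of a reading: 0.3 percentage points)

1. share of target in target plus isomer of the product A at 12 min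
2. share of target in target plus isomer of the product A at 4.0 d
3. which of target and isomer of the product A there is more of at 4.0 d

The ratio reads 0.0632 at 8.00 h and 0.104 at 20.0 h. Now move each reading by one scatter, 0.3 percentage points. The isomer reading at 20.0 h shifts the ratio at 4.0 d by 0.0880. The isomer reading at 8.00 h shifts it by 0.0706. The target reading at 20.0 h shifts it by 0.00915, less than either. So the error at 4.0 d comes through the two isomer readings, and they are weak: one scatter is 11.5% of the last isomer reading, against 1.20% of the last target reading.

The drift, the daily rise of that ratio, is 0.0816 d⁻¹. My reckoning gives a ratio of 0.362 at 4.0 d, so a target share, the selectivity, of 73.4%, with target ahead. One scatter on the last isomer reading spans 69.0% to 78.5%. At 12 min I can't read the ratio, because at 1.50 h its scatter of 0.0286 exceeds its value of 0.0190.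

The forecast says 99.5%, 78% and target ahead, adding “this is a long extrapolation”.

The flask gives 96.8% and 72.7%, with target ahead.

    starting material ⇌ dormant form (K = 0.320, k = 0.00745 h⁻¹)
    target ⇌ isomer of the product C (K = 28.0, k = 0.0138 h⁻¹)
    starting material ⇌ isomer of the product A (K = 0.309, k = 0.00263 h⁻¹)
    starting material ⇌ target (K = 0.720, k = 0.0799 h⁻¹)
    starting material ⇌ isomer of the product B (K = 1.70, k = 0.0291 h⁻¹)

The drift predicted a ratio of 0.362, and the flask stands at 0.376. The same drift serves the neighbour charged with 2.4 M, whose share is 72.7%. In this flask at 4.0 d, target goes on to isomer of the product C with a forward half-life of 2.1 d, shorter than the 3.4 d in which isomer of the product A goes back to starting material. Net formation of target is then 0.711 of its net loss, with 12.4% of target standing.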